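**Retrosynthetic overview** (chromene numbering: O1, C2, C3, C4, C4a, C5, C6, C7, C8, C8a)
1. Endgame: the two oxygens next to the acyl group are told apart (MOM on O7, methyl on O5). One acid operation then frees O7–H and the aryl ketone, which is carried as a dimethyl ketal.
2. Key disconnection: the bond from ring carbon C6 to the neighbouring ketone carbon. A lithiated 2,2,7-trimethylpyrano[4,3-b]pyran-5-one is acylated with the ketal ester of the whole aryl-diketone arm. In the same flask the 2-pyrone is recast into benzene ring A.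
3. Enabling feature: ring A (C4a, C5, C6, C7, C8, C8a) is a phloroglucinol with oxygen on C5, C7 and C8a, and the acyl-bearing C6 lies between C5–O and C7–O, so ring A is the enol form of a 2-acyl-1,3,5-triketone. C6 can therefore start as the methyl carbon of a 4-alkoxy-6-methyl-2-pyrone, C7 as the pyrone carbon on the ring oxygen and C5 as the lactone carbonyl. O1–C8a and C4–C4a already sit on the pyrone.
4. Ring order: 2-pyrone (bought), then the 2H-pyran ring (step 1, Knoevenagel/oxa-6π), then benzene ring A made out of the pyrone (step 4). The 4-oxyphenyl ring B is bought.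

Key step: step 4

Assumption: the o-hydroxybenzil is taken to rest in the open, hydrogen-bonded diketone form that the SMILES shows, not as its cyclic hemiketal. The target has no stereocentre.

Step 1
Reactants: 1 4-hydroxy-6-methyl-2H-pyran-2-one; 2 3-methylbut-2-enal
Product: 4 2,2,7-trimethyl-2H,5H-pyrano[4,3-b]pyran-5-one, via 1-oxatriene 3 (not isolated)
Conditions: ethylenediammonium diacetate (10 mol %), MeOH, 25 → 50 °C
Reagents that add atoms: none
Why: Knoevenagel condensation at C3 of the 4-hydroxypyrone gives 1-oxatriene 3, which closes through its C4 ketone oxygen by oxa-6π electrocyclisation (formal 3+3 annulation, the standard entry to 2H,5H-pyrano[4,3-b]pyran-5-ones), so that O1–C8a and C4–C4a of the later chromene are fixed here and no stereocentre arises.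

Step 2
Reactants: 5 2-(4-hydroxyphenyl)-2-oxoacetic acid
Product: 6 methyl 2-(4-hydroxyphenyl)-2,2-dimethoxyacetate
Conditions: HC(OMe)3 (5 equiv), cat. H2SO4, MeOH, 65 °C; NaHCO3 before concentration
Reagents that add atoms: trimethyl orthoformate COC(OC)OC; methanol CO
Why: Fischer esterification and acid-catalysed ketalisation run together, the orthoformate taking up the water and the neighbouring ester raising the electrophilicity of the ketone, and the hot acid is used here because no prenyl ether is present yet; no stereocentre arises.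

Step 3
Reactants: 6 methyl 2-(4-hydroxyphenyl)-2,2-dimethoxyacetate; 7 1-bromo-3-methylbut-2-ene
Product: 8 methyl 2,2-dimethoxy-2-{4-[(3-methylbut-2-en-1-yl)oxy]phenyl}acetate
Conditions: K2CO3, DMF, 25 °C
Reagents that add atoms: none
Why: Williamson ether synthesis, in which the phenoxide displaces the primary allylic bromide by SN2 at room temperature while ester and ketal are inert to K2CO3.

Step 4
Reactants: 4 2,2,7-trimethyl-2H,5H-pyrano[4,3-b]pyran-5-one; 8 methyl 2,2-dimethoxy-2-{4-[(3-methylbut-2-en-1-yl)oxy]phenyl}acetate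
Product: 12 1-(5,7-dihydroxy-2,2-dimethyl-2H-chromen-6-yl)-2,2-dimethoxy-2-{4-[(3-methylbut-2-en-1-yl)oxy]phenyl}ethan-1-one, via lateral lithio compound 9 (not isolated), via acylated pyranopyranone 10 (not isolated), via ring-opened keto ester 11 (not isolated)
Conditions: LiN(iPr)2 (2.2 equiv), THF, −78 °C; 8, −78 → 0 °C; then Mg(OMe)2 (4 equiv), MeOH, 65 °C; cold 1 M HCl to pH 5
Reagents that add atoms: none
Why: LiN(iPr)2 deprotonates the C7 methyl group of 4, which is vinylogous to the lactone carbonyl, and the lateral carbanion 9 attacks the ester of 8 (non-enolisable and activated by its two α-methoxy groups) in a crossed Claisen acylation that forms the bond between the future C6 and the ketone carbon, the second equivalent of base storing 10 as its enolate. Methoxide then opens the lactone at C5 to keto ester 11, the central carbon of its β-diketone closes onto the ester carbonyl (Dieckmann-type Claisen cyclisation, 6-exo-trig, the only ring closed), methoxide leaves again and enolisation of the cyclic triketone gives benzene ring A with O5 from the lactone carbonyl and O7 from the pyrone ring oxygen. The closest known reaction types are the lateral acylation of lithiated 4-alkoxy-6-methyl-2-pyrones, the Claisen condensation of 2,2-dialkoxy esters as α-ketoacyl donors and the Mg(OMe)2-induced biomimetic recyclisation of 6-(2-oxoalkyl)-2-pyrones to acylphloroglucinols, here run in one flask. No stereocentre is formed. The step needs the acyl group at C6 and not at C8, a Claisen and not an aldol mode of closure, and attack at the ester and not at the aryl ketone carbon: the first is built in because the acylated carbon itself becomes the ring atom between C5 and C7 while O1 and C4 already sit on C8a and C4a, the second because C4a bears no hydrogen and so cannot act as an aldol donor, the third because the ketone is masked as its dimethyl ketal. Acylation, ring opening and relactonisation are reversible, whereas aromatisation to the magnesium bis-phenoxide is not, so the equilibria should drain to 12.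

Step 5
Reactants: 12 1-(5,7-dihydroxy-2,2-dimethyl-2H-chromen-6-yl)-2,2-dimethoxy-2-{4-[(3-methylbut-2-en-1-yl)oxy]phenyl}ethan-1-one
Product: 13 1-[5-hydroxy-7-(methoxymethoxy)-2,2-dimethyl-2H-chromen-6-yl]-2,2-dimethoxy-2-{4-[(3-methylbut-2-en-1-yl)oxy]phenyl}ethan-1-one
Conditions: MOMCl (1.1 equiv), iPr2NEt, CH2Cl2, 0 °C
Reagents that add atoms: chloromethyl methyl ether (MOMCl) COCCl
Why: Site-selective MOM ether formation: O5–H is flanked by C4a and C6 and is held in the hydrogen bond to the ketone, whereas O7–H has the open C8–H side, so one equivalent of the chloride and a weak amine base should react at O7 and leave the second, now firmly chelated phenol untouched.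

Step 6
Reactants: 13 1-[5-hydroxy-7-(methoxymethoxy)-2,2-dimethyl-2H-chromen-6-yl]-2,2-dimethoxy-2-{4-[(3-methylbut-2-en-1-yl)oxy]phenyl}ethan-1-one
Product: 14 1-[5-methoxy-7-(methoxymethoxy)-2,2-dimethyl-2H-chromen-6-yl]-2,2-dimethoxy-2-{4-[(3-methylbut-2-en-1-yl)oxy]phenyl}ethan-1-one
Conditions: MeI (3 equiv), K2CO3, DMF, 40 °C
Reagents that add atoms: iodomethane (MeI) CI
Why: Williamson methylation of the remaining chelated phenol, which can be forced with excess MeI because 13 has no enolisable C–H (the carbon next to the ketone is the quaternary ketal carbon) and no other acidic site.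

Step 7
Reactants: 14 1-[5-methoxy-7-(methoxymethoxy)-2,2-dimethyl-2H-chromen-6-yl]-2,2-dimethoxy-2-{4-[(3-methylbut-2-en-1-yl)oxy]phenyl}ethan-1-one
Product: 15 ficucaricone C, 1-(7-hydroxy-5-methoxy-2,2-dimethyl-2H-chromen-6-yl)-2-{4-[(3-methylbut-2-en-1-yl)oxy]phenyl}ethane-1,2-dione
Conditions: 2 M aq. HCl (cat.), THF, 25 → 40 °C
Reagents that add atoms: water O
Why: Acid hydrolysis of both acetal-type groups in one operation: the MOM ether ortho to the ketone and the ketal, whose oxocarbenium ion is stabilised by the 4-alkoxyphenyl ring and can be intercepted by the freed O7–H, cleave in dilute aqueous acid under which the aryl prenyl ether and the 2,2-dimethylchromene should persist.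

**Compound list**
1 | 4-hydroxy-6-methyl-2H-pyran-2-one (triacetic acid lactone) | CC1=CC(O)=CC(=O)O1 | starting material
2 | 3-methylbut-2-enal | CC(C)=CC=O | starting material
3 | 6-methyl-3-(3-methylbut-2-en-1-ylidene)-2H-pyran-2,4(3H)-dione (1-oxatriene; geometry of the exocyclic alkene not defined, both forms converge) | CC1=CC(=O)C(=CC=C(C)C)C(=O)O1 | intermediate
4 | 2,2,7-trimethyl-2H,5H-pyrano[4,3-b]pyran-5-one | CC1=CC2=C(C=CC(C)(C)O2)C(=O)O1 | intermediate
5 | 2-(4-hydroxyphenyl)-2-oxoacetic acid | OC(=O)C(=O)c1ccc(O)cc1 | starting material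
6 | methyl 2-(4-hydroxyphenyl)-2,2-dimethoxyacetate | COC(=O)C(OC)(OC)c1ccc(O)cc1 | intermediate
7 | 1-bromo-3-methylbut-2-ene | CC(C)=CCBr | starting material
8 | methyl 2,2-dimethoxy-2-{4-[(3-methylbut-2-en-1-yl)oxy]phenyl}acetate | COC(=O)C(OC)(OC)c1ccc(OCC=C(C)C)cc1 | intermediate
9 | 7-(lithiomethyl)-2,2-dimethyl-2H,5H-pyrano[4,3-b]pyran-5-one | [Li]CC1=CC2=C(C=CC(C)(C)O2)C(=O)O1 | intermediate
10 | 7-(3,3-dimethoxy-3-{4-[(3-methylbut-2-en-1-yl)oxy]phenyl}-2-oxopropyl)-2,2-dimethyl-2H,5H-pyrano[4,3-b]pyran-5-one | COC(OC)(c1ccc(OCC=C(C)C)cc1)C(=O)CC1=CC2=C(C=CC(C)(C)O2)C(=O)O1 | intermediate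
11 | methyl 6-(5,5-dimethoxy-5-{4-[(3-methylbut-2-en-1-yl)oxy]phenyl}-2,4-dioxopentyl)-2,2-dimethyl-2H-pyran-5-carboxylate | COC(=O)C1=C(CC(=O)CC(=O)C(OC)(OC)c2ccc(OCC=C(C)C)cc2)OC(C)(C)C=C1 | intermediate
12 | 1-(5,7-dihydroxy-2,2-dimethyl-2H-chromen-6-yl)-2,2-dimethoxy-2-{4-[(3-methylbut-2-en-1-yl)oxy]phenyl}ethan-1-one | COC(OC)(c1ccc(OCC=C(C)C)cc1)C(=O)c1c(O)cc2OC(C)(C)C=Cc2c1O | intermediate
13 | 1-[5-hydroxy-7-(methoxymethoxy)-2,2-dimethyl-2H-chromen-6-yl]-2,2-dimethoxy-2-{4-[(3-methylbut-2-en-1-yl)oxy]phenyl}ethan-1-one | COCOc1cc2OC(C)(C)C=Cc2c(O)c1C(=O)C(OC)(OC)c1ccc(OCC=C(C)C)cc1 | intermediate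
14 | 1-[5-methoxy-7-(methoxymethoxy)-2,2-dimethyl-2H-chromen-6-yl]-2,2-dimethoxy-2-{4-[(3-methylbut-2-en-1-yl)oxy]phenyl}ethan-1-one | COCOc1cc2OC(C)(C)C=Cc2c(OC)c1C(=O)C(OC)(OC)c1ccc(OCC=C(C)C)cc1 | intermediate
15 | ficucaricone C | COc1c2c(cc(O)c1C(=O)C(=O)c1ccc(OCC=C(C)C)cc1)OC(C)(C)C=C2 | target

**Total step count:** 7. **Longest linear sequence:** 6 (steps 2, 3, 4, 5, 6, 7).

**Steps most likely to fail**

Step 4.
- **Risk:** Acyl substitution at the hindered ester may be slower than proton exchange. In the methoxide phase, retro-Claisen cleavage of the new β-diketone or alkoxide exchange at C8a may outrun ring closure in the mixed medium.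
- **Fallback:** It sets out from 8 and 4 and comes back at 10. It makes the same bond at the alcohol oxidation level and separates the two events.
  - Ester 8 is reduced with iBu2AlH (CH2Cl2, −78 °C) to 2,2-dimethoxy-2-{4-[(3-methylbut-2-en-1-yl)oxy]phenyl}acetaldehyde F1.
  - Lithio compound 9, made from 4 as before, adds irreversibly to this non-enolisable aldehyde. This gives racemic 7-(2-hydroxy-3,3-dimethoxy-3-{4-[(3-methylbut-2-en-1-yl)oxy]phenyl}propyl)-2,2-dimethyl-2H,5H-pyrano[4,3-b]pyran-5-one F2.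
  - Dess–Martin periodinane oxidises F2 to 10, now isolated.
  - Pure 10 is recyclised through 11 to 12 with Mg(OMe)2 in MeOH as an operation of its own.

Step 5.
- **Risk:** The small chloride may discriminate poorly between the two ortho-acyl phenols, or may protect both.
- **Fallback:** It sets out from 12 and comes back at 15. It lets steric bulk decide and avoids base in the methylation.
  - iPr3SiCl and imidazole in DMF should silylate only the open O7, giving 1-{5-hydroxy-2,2-dimethyl-7-[(triisopropylsilyl)oxy]-2H-chromen-6-yl}-2,2-dimethoxy-2-{4-[(3-methylbut-2-en-1-yl)oxy]phenyl}ethan-1-one F3.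
  - Mitsunobu methylation (MeOH, PPh3, diisopropyl azodicarboxylate, THF) gives 1-{5-methoxy-2,2-dimethyl-7-[(triisopropylsilyl)oxy]-2H-chromen-6-yl}-2,2-dimethoxy-2-{4-[(3-methylbut-2-en-1-yl)oxy]phenyl}ethan-1-one F4.
  - Bu4NF in THF frees 1-(7-hydroxy-5-methoxy-2,2-dimethyl-2H-chromen-6-yl)-2,2-dimethoxy-2-{4-[(3-methylbut-2-en-1-yl)oxy]phenyl}ethan-1-one F5.
  - Only the ketal of F5 remains to be hydrolysed, with very dilute aqueous acid, to give 15.

Step 7.
- **Risk:** Acid-induced ionisation of the aryl prenyl ether (loss or migration of the prenyl group), or hydration of an alkene, may occur before the MOM ether and the ketal are fully cleaved.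
- **Fallback:** It sets out from 6 and comes back at 15. It keeps the prenyl ether out of every acidic step and sets it last.
  - Phenol 6 is protected (MOMCl, iPr2NEt) as methyl 2,2-dimethoxy-2-[4-(methoxymethoxy)phenyl]acetate F6.
  - F6 replaces 8 under the conditions of step 4. With 9 it passes through 7-{3,3-dimethoxy-3-[4-(methoxymethoxy)phenyl]-2-oxopropyl}-2,2-dimethyl-2H,5H-pyrano[4,3-b]pyran-5-one F7 and methyl 6-{5,5-dimethoxy-5-[4-(methoxymethoxy)phenyl]-2,4-dioxopentyl}-2,2-dimethyl-2H-pyran-5-carboxylate F8, neither isolated.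
  - The product of that operation is 1-(5,7-dihydroxy-2,2-dimethyl-2H-chromen-6-yl)-2,2-dimethoxy-2-[4-(methoxymethoxy)phenyl]ethan-1-one F9.
  - The conditions of step 5 give 1-[5-hydroxy-7-(methoxymethoxy)-2,2-dimethyl-2H-chromen-6-yl]-2,2-dimethoxy-2-[4-(methoxymethoxy)phenyl]ethan-1-one F10.
  - The conditions of step 6 give 1-[5-methoxy-7-(methoxymethoxy)-2,2-dimethyl-2H-chromen-6-yl]-2,2-dimethoxy-2-[4-(methoxymethoxy)phenyl]ethan-1-one F11.
  - Aqueous HCl in THF removes all three acetal groups to give 1-(7-hydroxy-5-methoxy-2,2-dimethyl-2H-chromen-6-yl)-2-(4-hydroxyphenyl)ethane-1,2-dione F12.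
  - One equivalent each of 7 and K2CO3 in acetone alkylates the only non-chelated phenol of F12, on ring B, to give 15.

**Further compounds**
F1 | step 4 | 2,2-dimethoxy-2-{4-[(3-methylbut-2-en-1-yl)oxy]phenyl}acetaldehyde | COC(OC)(C=O)c1ccc(OCC=C(C)C)cc1
F2 | step 4 | 7-(2-hydroxy-3,3-dimethoxy-3-{4-[(3-methylbut-2-en-1-yl)oxy]phenyl}propyl)-2,2-dimethyl-2H,5H-pyrano[4,3-b]pyran-5-one (racemic) | COC(OC)(c1ccc(OCC=C(C)C)cc1)C(O)CC1=CC2=C(C=CC(C)(C)O2)C(=O)O1
F3 | step 5 | 1-{5-hydroxy-2,2-dimethyl-7-[(triisopropylsilyl)oxy]-2H-chromen-6-yl}-2,2-dimethoxy-2-{4-[(3-methylbut-2-en-1-yl)oxy]phenyl}ethan-1-one | COC(OC)(c1ccc(OCC=C(C)C)cc1)C(=O)c1c(O[Si](C(C)C)(C(C)C)C(C)C)cc2OC(C)(C)C=Cc2c1O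
F4 | step 5 | 1-{5-methoxy-2,2-dimethyl-7-[(triisopropylsilyl)oxy]-2H-chromen-6-yl}-2,2-dimethoxy-2-{4-[(3-methylbut-2-en-1-yl)oxy]phenyl}ethan-1-one | COC(OC)(c1ccc(OCC=C(C)C)cc1)C(=O)c1c(O[Si](C(C)C)(C(C)C)C(C)C)cc2OC(C)(C)C=Cc2c1OC
F5 | step 5 | 1-(7-hydroxy-5-methoxy-2,2-dimethyl-2H-chromen-6-yl)-2,2-dimethoxy-2-{4-[(3-methylbut-2-en-1-yl)oxy]phenyl}ethan-1-one | COC(OC)(c1ccc(OCC=C(C)C)cc1)C(=O)c1c(O)cc2OC(C)(C)C=Cc2c1OC
F6 | step 7 | methyl 2,2-dimethoxy-2-[4-(methoxymethoxy)phenyl]acetate | COCOc1ccc(cc1)C(OC)(OC)C(=O)OC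
F7 | step 7 | 7-{3,3-dimethoxy-3-[4-(methoxymethoxy)phenyl]-2-oxopropyl}-2,2-dimethyl-2H,5H-pyrano[4,3-b]pyran-5-one | COCOc1ccc(cc1)C(OC)(OC)C(=O)CC1=CC2=C(C=CC(C)(C)O2)C(=O)O1
F8 | step 7 | methyl 6-{5,5-dimethoxy-5-[4-(methoxymethoxy)phenyl]-2,4-dioxopentyl}-2,2-dimethyl-2H-pyran-5-carboxylate | COCOc1ccc(cc1)C(OC)(OC)C(=O)CC(=O)CC1=C(C=CC(C)(C)O1)C(=O)OC
F9 | step 7 | 1-(5,7-dihydroxy-2,2-dimethyl-2H-chromen-6-yl)-2,2-dimethoxy-2-[4-(methoxymethoxy)phenyl]ethan-1-one | COCOc1ccc(cc1)C(OC)(OC)C(=O)c1c(O)cc2OC(C)(C)C=Cc2c1O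
F10 | step 7 | 1-[5-hydroxy-7-(methoxymethoxy)-2,2-dimethyl-2H-chromen-6-yl]-2,2-dimethoxy-2-[4-(methoxymethoxy)phenyl]ethan-1-one | COCOc1ccc(cc1)C(OC)(OC)C(=O)c1c(OCOC)cc2OC(C)(C)C=Cc2c1O
F11 | step 7 | 1-[5-methoxy-7-(methoxymethoxy)-2,2-dimethyl-2H-chromen-6-yl]-2,2-dimethoxy-2-[4-(methoxymethoxy)phenyl]ethan-1-one | COCOc1ccc(cc1)C(OC)(OC)C(=O)c1c(OCOC)cc2OC(C)(C)C=Cc2c1OC
F12 | step 7 | 1-(7-hydroxy-5-methoxy-2,2-dimethyl-2H-chromen-6-yl)-2-(4-hydroxyphenyl)ethane-1,2-dione | COc1c2c(cc(O)c1C(=O)C(=O)c1ccc(O)cc1)OC(C)(C)C=C2
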